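**Assumption:** the target has no stereocentre and no stereogenic axis or alkene, so "single enantiomer" is moot; the only stereo-elements on the route (the E-alkene of 6, the racemic centres of 5 and 7) are erased before the end. The route is a design from known reaction types and has not been run.

## Retrosynthetic overview

1. The pyranone C ring is the only ring built and is formed last, by oxidative cyclisation (O1–C2 bond, then C2=C3) of a 2'-hydroxychalcone.
2. The chalcone is cut at Cα=Cβ: Claisen–Schmidt condensation of 2'-hydroxy-3',4',6'-trimethoxyacetophenone with 2,3,4-trimethoxybenzaldehyde.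
3. The acetophenone comes from 1,2,3,5-tetramethoxybenzene by Friedel–Crafts acetylation with in-flask chelation-controlled mono-demethylation.
4. The A and B rings are bought fully oxygenated, and the single free phenol fixes the 5,7,8-pattern unambiguously.

## Route

Step 1
Reactants: 1 1,2,3,5-tetramethoxybenzene
Product: 3 2'-hydroxy-3',4',6'-trimethoxyacetophenone, via tetramethoxyacetophenone 2 (not isolated)
Conditions: AcCl (1.2 equiv), AlCl3 (2.5 equiv), Et2O, 0 °C → rt, 24 h; then ice/2 M HCl
Reagents that add atoms: acetyl chloride, CC(Cl)=O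
Why: Friedel–Crafts acylation occurs at the only free (symmetry-equivalent, triply activated) position of 1, and excess AlCl3 chelated to the new carbonyl then cleaves the most congested flanking ether (the 2'-OMe buttressed by the 3'-OMe) in a chelation-controlled Lewis-acid demethylation that stops at the six-membered aluminium phenoxide chelate; no stereocentre is formed.

Step 2
Reactants: 3 2'-hydroxy-3',4',6'-trimethoxyacetophenone; 4 2,3,4-trimethoxybenzaldehyde
Product: 6 (E)-2'-hydroxy-2,3,3',4,4',6'-hexamethoxychalcone, via aldol adduct 5 (not isolated)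
Conditions: KOH (50% aq., 5 equiv), EtOH, rt, 24–48 h; then 2 M HCl to pH ~4 at 0 °C
Reagents that add atoms: none
Why: Claisen–Schmidt (crossed aldol) condensation, in which the methyl-ketone enolate of 3 adds to the non-enolisable aldehyde 4 and E1cB loss of water from racemic aldol 5 gives the conjugated enone with thermodynamically set E geometry, leaving no stereocentre.

Step 3
Reactants: 6 (E)-2'-hydroxy-2,3,3',4,4',6'-hexamethoxychalcone
Product: 8 2',3',4',5,7,8-hexamethoxyflavone, via flavanone 7 (not isolated)
Conditions: I2 (10 mol %), DMSO, 130 °C, 2 h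
Reagents that add atoms: none
Why: Iodine-mediated oxidative cyclisation, in which 6-endo oxa-Michael addition of the single free 2'-OH gives racemic flavanone 7, α-iodination and loss of HI install the C2=C3 bond, and DMSO re-oxidises HI to I2 so iodine stays catalytic; the C2 centre of 7 is erased and the achiral target results.

## Compound list

1 | 1,2,3,5-tetramethoxybenzene | COc1cc(OC)c(OC)c(OC)c1 | starting material
2 | 2',3',4',6'-tetramethoxyacetophenone (not isolated) | CC(=O)c1c(OC)cc(OC)c(OC)c1OC | intermediate
3 | 2'-hydroxy-3',4',6'-trimethoxyacetophenone | CC(=O)c1c(OC)cc(OC)c(OC)c1O | intermediate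
4 | 2,3,4-trimethoxybenzaldehyde | COc1ccc(C=O)c(OC)c1OC | starting material
5 | 3-hydroxy-1-(2-hydroxy-3,4,6-trimethoxyphenyl)-3-(2,3,4-trimethoxyphenyl)propan-1-one, racemic aldol adduct (not isolated) | COc1ccc(C(O)CC(=O)c2c(OC)cc(OC)c(OC)c2O)c(OC)c1OC | intermediate
6 | (E)-1-(2-hydroxy-3,4,6-trimethoxyphenyl)-3-(2,3,4-trimethoxyphenyl)prop-2-en-1-one, the (E)-chalcone | COc1ccc(/C=C/C(=O)c2c(OC)cc(OC)c(OC)c2O)c(OC)c1OC | intermediate
7 | 5,7,8-trimethoxy-2-(2,3,4-trimethoxyphenyl)chroman-4-one, racemic flavanone (not isolated) | COc1ccc(C2CC(=O)c3c(OC)cc(OC)c(OC)c3O2)c(OC)c1OC | intermediate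
8 | 2',3',4',5,7,8-hexamethoxyflavone, achiral | COc1ccc(-c2cc(=O)c3c(OC)cc(OC)c(OC)c3o2)c(OC)c1OC | target

## Summary

Total step count: 3.
Longest linear sequence: 3 steps (1 → 3 → 6 → 8); aldehyde 4 is used as bought.

## Steps most likely to fail, with fallbacks

**Step 1.** The one-pot reaction may stop at 2, or cleave the 6'-ether or more than one ether. The fallback sets out from 2 and comes back at 3. Compound 2 is isolable when the acylation is run with 1.1 equiv AlCl3 at 0 °C. Instead of a selective mono-cleavage, both carbonyl-flanking ethers are removed on purpose with BCl3 (2.5 equiv, CH2Cl2, 0 °C → rt) to give 2',6'-dihydroxy-3',4'-dimethoxyacetophenone F1. The selectivity is then set in an alkylation: Me2SO4 (1.0 equiv), K2CO3, acetone, rt → reflux methylates the unhindered 6'-oxygen. The 2'-OH, wedged between the carbonyl and the 3'-OMe and left as the chelated phenol, stays free, giving 3.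

**Step 2.** The hindered, electron-rich partners may condense slowly, 4 may undergo Cannizzaro loss, or chalcone/flavanone mixtures may form. The fallback sets out from 3 and comes back at 8, skipping 6 and step 3, by a Baker–Venkataraman sequence that brings the B-ring carbon in at the acid oxidation level. O-Acylation of 3 with 2,3,4-trimethoxybenzoyl chloride F2 (pyridine, rt) gives 2-acetyl-3,5,6-trimethoxyphenyl 2,3,4-trimethoxybenzoate F3. KOH in pyridine at 50 °C moves the aroyl group to carbon to give 1-(2-hydroxy-3,4,6-trimethoxyphenyl)-3-(2,3,4-trimethoxyphenyl)propane-1,3-dione F4. Cyclodehydration (cat. H2SO4, AcOH, 100 °C) gives 8.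

**Step 3.** HI at 130 °C may cleave the 5-OMe, iodine may substitute the activated C6 position, or the reaction may stall at 7. The fallback sets out from 6 and comes back at 8 without any halogen. Compound 6 is isomerised to flavanone 7, now isolated (NaOAc, EtOH, reflux). Soft enolisation (TMSOTf, Et3N, CH2Cl2, 0 °C) gives racemic 5,7,8-trimethoxy-2-(2,3,4-trimethoxyphenyl)-4-(trimethylsilyloxy)-2H-chromene F5. Saegusa–Ito dehydrogenation (Pd(OAc)2, MeCN, rt) gives 8.

## Further compounds

F1 | step 1 | 2',6'-dihydroxy-3',4'-dimethoxyacetophenone | CC(=O)c1c(O)cc(OC)c(OC)c1O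
F2 | step 2 | 2,3,4-trimethoxybenzoyl chloride | COc1ccc(C(=O)Cl)c(OC)c1OC
F3 | step 2 | 2-acetyl-3,5,6-trimethoxyphenyl 2,3,4-trimethoxybenzoate | CC(=O)c1c(OC)cc(OC)c(OC)c1OC(=O)c1ccc(OC)c(OC)c1OC
F4 | step 2 | 1-(2-hydroxy-3,4,6-trimethoxyphenyl)-3-(2,3,4-trimethoxyphenyl)propane-1,3-dione | COc1ccc(C(=O)CC(=O)c2c(OC)cc(OC)c(OC)c2O)c(OC)c1OC
F5 | step 3 | 5,7,8-trimethoxy-2-(2,3,4-trimethoxyphenyl)-4-(trimethylsilyloxy)-2H-chromene, racemic | COc1ccc(C2C=C(O[Si](C)(C)C)c3c(OC)cc(OC)c(OC)c3O2)c(OC)c1OC
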